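**Strategy.** The cyclopentane-1,3-dione ring of the target (C1, C8, C5, C6, C7; bicyclo[3.2.1]octane locants, C1 = prenylated bridgehead) and its exocyclic enoyl carbon C1′ are read as a ring-contracted cyclohexane-1,3,5-trione in which C1′ sat between C6 and C7. Cutting C1–C8 and C5–C6 then opens both rings to one chain. The key step, a base-triggered Claisen–Dieckmann cascade, forms these two bonds, both rings and both quaternary bridgeheads in one operation from a linear β-keto S-phenyl thioester (latent acylketene at C8) tethered through C4–C3–C2 to a dioxinone (C1 nucleophile, masked C6 acyl donor). Oxidation, acetylide addition and an α-ketol shift then contract the triketone ring.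

Key step: step 10

Remark on locants: in the Why lines atoms carry their target locants (C1 prenylated bridgehead, C2 CH2, C3 CH-prenyl, C4 CMe2, C5 acylated bridgehead, C6 ring ketone, C7 carbinol carbon, C8 bridging ketone, C1′ enoyl carbonyl carbon). Ring B is the carbocycle C1–C2–C3–C4–C5–C8; ring A is the triketone ring of 22 (C5, C6, C1′, C7, C1, C8).

Remark on the target: the (Z)-γ-hydroxy enone is taken in the open-chain form drawn; it may equilibrate with its cyclic hemiketal.

Step 1
Reactants: 1 3,3-dimethylpent-4-enoic acid; 2 (4S)-4-benzyl-1,3-oxazolidin-2-one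
Product: 4 (4S)-4-benzyl-3-(3,3-dimethylpent-4-enoyl)-1,3-oxazolidin-2-one, via mixed pivalic anhydride 3 (not isolated)
Conditions: t-BuCOCl, Et3N, THF, −20 °C; then 2, LiCl, −20 °C to rt
Reagents that add atoms: none
Why: N-acylation of the oxazolidinone by the mixed anhydride (attachment of an Evans auxiliary) should proceed cleanly, and no stereocentre is formed.

Step 2
Reactants: 4 imide; 5 1-bromo-3-methylbut-2-ene (prenyl bromide)
Product: 6 (4S)-4-benzyl-3-[(2S)-5-methyl-2-(2-methylbut-3-en-2-yl)hex-4-enoyl]-1,3-oxazolidin-2-one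
Conditions: NaN(SiMe3)2, THF, −78 °C; then 5, −78 to −20 °C
Reagents that add atoms: none
Why: Evans asymmetric alkylation, in which the benzyl group shields one face of the chelated Z-enolate so that the allylic bromide enters from the other face and sets C3 (2S in the imide).

Step 3
Reactants: 6 prenylated imide
Product: 7 (2S)-5-methyl-2-(2-methylbut-3-en-2-yl)hex-4-en-1-ol
Conditions: LiBH4, MeOH (1 equiv), Et2O, 0 °C
Reagents that add atoms: none
Why: Reductive cleavage of the imide should give the primary alcohol (future C2) without touching C3 or the alkenes, and the auxiliary is recovered.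

Step 4
Reactants: 7 alcohol; 8 2,2,6-trimethyl-4H-1,3-dioxin-4-one
Product: 10 2,2-dimethyl-6-[(3S)-6-methyl-3-(2-methylbut-3-en-2-yl)hept-5-en-1-yl]-4H-1,3-dioxin-4-one, via primary triflate 9 (not isolated)
Conditions: 7: Tf2O, 2,6-lutidine, CH2Cl2, −78 °C; 8: LiN(i-Pr)2, THF, −78 °C, then DMPU and crude 9, −78 to −40 °C
Reagents that add atoms: none
Why: γ-Alkylation of the dioxinone lithium dienolate (side-chain elongation of a vinylogous ester enolate) by a primary triflate reactive enough for the β-branched centre; this forms C1–C2 and C3 is not involved.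

Step 5
Reactants: 10 dioxinone; 5 1-bromo-3-methylbut-2-ene
Product: 11 6-[(7R)-2,10-dimethyl-7-(2-methylbut-3-en-2-yl)undeca-2,9-dien-5-yl]-2,2-dimethyl-4H-1,3-dioxin-4-one (both C5 epimers)
Conditions: LiN(i-Pr)2, THF, DMPU, −78 °C; then 5, −78 to −30 °C
Reagents that add atoms: none
Why: Second γ-alkylation of the dioxinone dienolate with a reactive allylic bromide; the new centre (future C1) forms without control, which is harmless because it is re-enolised in step 10.

Step 6
Reactants: 11 diprenyl dioxinone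
Product: 13 6-[(7R)-7-(4-hydroxy-2-methylbutan-2-yl)-2,10-dimethylundeca-2,9-dien-5-yl]-2,2-dimethyl-4H-1,3-dioxin-4-one, via B-alkyl-9-BBN adduct 12 (not isolated)
Conditions: 9-BBN, THF, 0 °C to rt; then 30% H2O2, aq. NaOAc, 0 °C to rt
Reagents that add atoms: hydrogen peroxide, OO
Why: Brown hydroboration–oxidation, in which 9-BBN should add anti-Markovnikov to the monosubstituted vinyl group far faster than to the trisubstituted prenyl alkenes or the dioxinone.

Step 7
Reactants: 13 primary alcohol
Product: 15 (4R)-4-[2-(2,2-dimethyl-4-oxo-4H-1,3-dioxin-6-yl)-5-methylhex-4-en-1-yl]-3,3,7-trimethyloct-6-enoic acid, via aldehyde 14 (not isolated)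
Conditions: TEMPO (cat.), PhI(OAc)2, MeCN/H2O, rt
Reagents that add atoms: water, O
Why: Oxoammonium oxidation in aqueous acetonitrile should take the primary alcohol through the aldehyde hydrate to the acid (C8) and leave trisubstituted alkenes alone.

Step 8
Reactants: 15 acid; 16 benzenethiol
Product: 17 S-phenyl (4R)-4-[2-(2,2-dimethyl-4-oxo-4H-1,3-dioxin-6-yl)-5-methylhex-4-en-1-yl]-3,3,7-trimethyloct-6-enethioate
Conditions: DCC, DMAP (cat.), CH2Cl2, 0 °C to rt
Reagents that add atoms: none
Why: Steglich-type carbodiimide coupling should give the thioester that allows soft enolisation in step 9 and thiolate loss in step 10.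

Step 9
Reactants: 17 thioester; 18 2-methylpropanoyl chloride
Product: 19 S-phenyl (4R)-4-[2-(2,2-dimethyl-4-oxo-4H-1,3-dioxin-6-yl)-5-methylhex-4-en-1-yl]-3,3,7-trimethyl-2-(2-methylpropanoyl)oct-6-enethioate (epimers at C2 of the chain and at the dioxinone-bearing carbon)
Conditions: MgBr2·OEt2, i-Pr2NEt, CH2Cl2, rt
Reagents that add atoms: none
Why: Soft enolisation of the thioester and C-acylation by the acid chloride (a crossed Claisen without strong base) should spare the dioxinone γ-proton; the new centre (C5) is epimerisable and is erased in step 10.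

Step 10
Reactants: 19 β-keto thioester
Product: 22 (1S,5R,7R)-6,6-dimethyl-1,7-bis(3-methylbut-2-en-1-yl)-5-(2-methylpropanoyl)bicyclo[3.3.1]nonane-2,4,9-trione (drawn as the triketone; expected as its enol), via acylketene 20 (not isolated), via monocyclic diketone 21 (not isolated)
Conditions: LiN(SiMe3)2 (2.3 equiv), THF, −78 °C to rt, then 60 °C; aq. HCl
Reagents that add atoms: none
Why: The base enolises the β-keto thioester, which loses thiophenoxide (E1cB) to give acylketene 20, and also deprotonates the dioxinone γ-carbon; this carbon (C1) adds to the ketene carbon (C8) to give the enolate of 21, whose α-carbon (C5) then attacks the dioxinone carbonyl (C6) with loss of acetone, the enolate of the cyclic 1,3-diketone being the thermodynamic sink. The closest known reactions are the γ-C-acylation of dioxinone dienolates (keto-dioxinone synthesis), the Lacey–Dieckmann C-acylation of 1,3-dicarbonyl compounds by esters and the Effenberger bicyclisation. Ring B closes in a 6-(enolexo)-exo-dig mode on the ketene and ring A in a 6-(enolendo)-exo-trig mode on the dioxinone carbonyl. C1 is set in the first closure relative to C3: in a chair-like transition state the C3 prenyl group is equatorial and the planar dienolate, with its bulkier chain syn to the ring oxygen, is expected to sit pseudo-axial (least allylic strain), cis to H-3, and C5 is then fixed because the second ring can only bridge cis-diaxially. The step needs C- rather than O-acylation in the bridging event: O-acylation through the C8 oxygen would require a tetrasubstituted exocyclic enol ester between two quaternary carbons, O-acylation through the isobutyryl oxygen would require an eight-membered ring, and the fully substituted C1 blocks aromatisation to a pyranone.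

Step 11
Reactants: 22 bicyclic trione
Product: 23 (1R,5R,7R)-6,6-dimethyl-1,7-bis(3-methylbut-2-en-1-yl)-5-(2-methylpropanoyl)bicyclo[3.3.1]nonane-2,3,4,9-tetrone (may be obtained as the hydrate of the central ketone and is dried before use)
Conditions: Dess–Martin periodinane, pyridine, CH2Cl2, rt
Reagents that add atoms: Dess–Martin periodinane (oxygen donor), CC(=O)OI1(OC(C)=O)(OC(C)=O)OC(=O)c2ccccc12
Why: Periodinane oxidation of an enolised 1,3-dicarbonyl compound at its central carbon (C1′) should give the vicinal tricarbonyl, while alkenes and the non-enolisable ketones stay untouched.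

Step 12
Reactants: 23 tetrone; 24 2-methylbut-3-yn-2-ol
Product: 26 (1S,3R,5R,7S)-7-hydroxy-7-(4-hydroxy-4-methylpent-2-ynoyl)-4,4-dimethyl-1,3-bis(3-methylbut-2-en-1-yl)-5-(2-methylpropanoyl)bicyclo[3.2.1]octane-6,8-dione, via tertiary carbinol 25 (not isolated)
Conditions: 24, n-BuLi (2 equiv), THF, −78 to 0 °C; then 23, −78 °C to rt; aq. NH4Cl
Reagents that add atoms: none
Why: The lithium acetylide should add to the most electrophilic, central carbonyl (C1′) from the exo face, and the tertiary alkoxide then undergoes a reversible α-ketol (acyloin) 1,2-acyl shift of C6 from C1′ to C7 (the humulone-to-isohumulone type of ring contraction), thermodynamic control placing the carbinol next to the less hindered C1 with the ynoyl group exo and the hydroxyl syn to the C2–C4 bridge.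

Step 13
Reactants: 26 ynone
Product: 27 (1S,3R,5R,7S)-7-hydroxy-7-[(2Z)-4-hydroxy-4-methylpent-2-enoyl]-4,4-dimethyl-1,3-bis(3-methylbut-2-en-1-yl)-5-(2-methylpropanoyl)bicyclo[3.2.1]octane-6,8-dione (target)
Conditions: H2 (1 atm), Pd/CaCO3 poisoned with Pb(OAc)2, quinoline, EtOAc, 0 °C
Reagents that add atoms: none
Why: Lindlar semi-hydrogenation adds hydrogen syn to the ynone and should give the Z-enone, while trisubstituted alkenes and ketones are not reduced.

**Compound list**

1 | 3,3-dimethylpent-4-enoic acid | C=CC(C)(C)CC(=O)O | starting material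
2 | (4S)-4-benzyl-1,3-oxazolidin-2-one | O=C1N[C@@H](Cc2ccccc2)CO1 | starting material
3 | 3,3-dimethylpent-4-enoic pivalic anhydride | C=CC(C)(C)CC(=O)OC(=O)C(C)(C)C | intermediate
4 | (4S)-4-benzyl-3-(3,3-dimethylpent-4-enoyl)-1,3-oxazolidin-2-one | C=CC(C)(C)CC(=O)N1[C@@H](Cc2ccccc2)COC1=O | intermediate
5 | 1-bromo-3-methylbut-2-ene (prenyl bromide) | CC(C)=CCBr | starting material
6 | (4S)-4-benzyl-3-[(2S)-5-methyl-2-(2-methylbut-3-en-2-yl)hex-4-enoyl]-1,3-oxazolidin-2-one | CC(C)=CC[C@@H](C(C)(C)C=C)C(=O)N1[C@@H](Cc2ccccc2)COC1=O | intermediate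
7 | (2S)-5-methyl-2-(2-methylbut-3-en-2-yl)hex-4-en-1-ol | CC(C)=CC[C@@H](C(C)(C)C=C)CO | intermediate
8 | 2,2,6-trimethyl-4H-1,3-dioxin-4-one | CC1=CC(=O)OC(C)(C)O1 | starting material
9 | (2S)-5-methyl-2-(2-methylbut-3-en-2-yl)hex-4-en-1-yl trifluoromethanesulfonate | CC(C)=CC[C@@H](C(C)(C)C=C)COS(=O)(=O)C(F)(F)F | intermediate
10 | 2,2-dimethyl-6-[(3S)-6-methyl-3-(2-methylbut-3-en-2-yl)hept-5-en-1-yl]-4H-1,3-dioxin-4-one | CC(C)=CC[C@@H](C(C)(C)C=C)CCC1=CC(=O)OC(C)(C)O1 | intermediate
11 | 6-[(7R)-2,10-dimethyl-7-(2-methylbut-3-en-2-yl)undeca-2,9-dien-5-yl]-2,2-dimethyl-4H-1,3-dioxin-4-one (both C5 epimers) | CC(C)=CC[C@@H](C(C)(C)C=C)CC(CC=C(C)C)C1=CC(=O)OC(C)(C)O1 | intermediate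
12 | B-alkyl-9-borabicyclo[3.3.1]nonane from 11 (boron on the former vinyl CH2) | CC(C)=CC[C@@H](C(C)(C)CCB1C2CCCC1CCC2)CC(CC=C(C)C)C1=CC(=O)OC(C)(C)O1 | intermediate
13 | 6-[(7R)-7-(4-hydroxy-2-methylbutan-2-yl)-2,10-dimethylundeca-2,9-dien-5-yl]-2,2-dimethyl-4H-1,3-dioxin-4-one | CC(C)=CC[C@@H](C(C)(C)CCO)CC(CC=C(C)C)C1=CC(=O)OC(C)(C)O1 | intermediate
14 | (4R)-4-[2-(2,2-dimethyl-4-oxo-4H-1,3-dioxin-6-yl)-5-methylhex-4-en-1-yl]-3,3,7-trimethyloct-6-enal | CC(C)=CC[C@@H](C(C)(C)CC=O)CC(CC=C(C)C)C1=CC(=O)OC(C)(C)O1 | intermediate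
15 | (4R)-4-[2-(2,2-dimethyl-4-oxo-4H-1,3-dioxin-6-yl)-5-methylhex-4-en-1-yl]-3,3,7-trimethyloct-6-enoic acid | CC(C)=CC[C@@H](C(C)(C)CC(=O)O)CC(CC=C(C)C)C1=CC(=O)OC(C)(C)O1 | intermediate
16 | benzenethiol | Sc1ccccc1 | starting material
17 | S-phenyl (4R)-4-[2-(2,2-dimethyl-4-oxo-4H-1,3-dioxin-6-yl)-5-methylhex-4-en-1-yl]-3,3,7-trimethyloct-6-enethioate | CC(C)=CC[C@@H](C(C)(C)CC(=O)Sc1ccccc1)CC(CC=C(C)C)C1=CC(=O)OC(C)(C)O1 | intermediate
18 | 2-methylpropanoyl chloride | CC(C)C(=O)Cl | starting material
19 | S-phenyl (4R)-4-[2-(2,2-dimethyl-4-oxo-4H-1,3-dioxin-6-yl)-5-methylhex-4-en-1-yl]-3,3,7-trimethyl-2-(2-methylpropanoyl)oct-6-enethioate (epimers at C2 and at the dioxinone-bearing carbon) | CC(C)=CC[C@@H](C(C)(C)C(C(=O)C(C)C)C(=O)Sc1ccccc1)CC(CC=C(C)C)C1=CC(=O)OC(C)(C)O1 | intermediate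
20 | acylketene from 19 by loss of benzenethiol (ketene carbon = C8; drawn neutral) | CC(C)=CC[C@@H](C(C)(C)C(=C=O)C(=O)C(C)C)CC(CC=C(C)C)C1=CC(=O)OC(C)(C)O1 | intermediate
21 | 6-[(1S,5R)-4,4-dimethyl-1,5-bis(3-methylbut-2-en-1-yl)-3-(2-methylpropanoyl)-2-oxocyclohexyl]-2,2-dimethyl-4H-1,3-dioxin-4-one (prenyl groups cis; C3 epimerisable) | CC(C)=CC[C@@H]1C[C@@](CC=C(C)C)(C2=CC(=O)OC(C)(C)O2)C(=O)C(C(=O)C(C)C)C1(C)C | intermediate
22 | (1S,5R,7R)-6,6-dimethyl-1,7-bis(3-methylbut-2-en-1-yl)-5-(2-methylpropanoyl)bicyclo[3.3.1]nonane-2,4,9-trione | CC(C)=CC[C@@H]1C[C@]2(CC=C(C)C)C(=O)[C@@](C(=O)C(C)C)(C(=O)CC2=O)C1(C)C | intermediate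
23 | (1R,5R,7R)-6,6-dimethyl-1,7-bis(3-methylbut-2-en-1-yl)-5-(2-methylpropanoyl)bicyclo[3.3.1]nonane-2,3,4,9-tetrone | CC(C)=CC[C@@H]1C[C@]2(CC=C(C)C)C(=O)[C@@](C(=O)C(C)C)(C(=O)C(=O)C2=O)C1(C)C | intermediate
24 | 2-methylbut-3-yn-2-ol | CC(C)(O)C#C | starting material
25 | 3-hydroxy-3-(3-hydroxy-3-methylbut-1-yn-1-yl) adduct of 23 at the central ketone (alkynyl group exo; other centres as in 23) | CC(C)=CC[C@@H]1C[C@]2(CC=C(C)C)C(=O)[C@@](C(=O)C(C)C)(C(=O)[C@@](O)(C#CC(C)(C)O)C2=O)C1(C)C | intermediate
26 | (1S,3R,5R,7S)-7-hydroxy-7-(4-hydroxy-4-methylpent-2-ynoyl)-4,4-dimethyl-1,3-bis(3-methylbut-2-en-1-yl)-5-(2-methylpropanoyl)bicyclo[3.2.1]octane-6,8-dione | CC(C)=CC[C@@H]1C[C@]2(CC=C(C)C)C(=O)[C@@](C(=O)C(C)C)(C(=O)[C@@]2(O)C(=O)C#CC(C)(C)O)C1(C)C | intermediate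
27 | (1S,3R,5R,7S)-7-hydroxy-7-[(2Z)-4-hydroxy-4-methylpent-2-enoyl]-4,4-dimethyl-1,3-bis(3-methylbut-2-en-1-yl)-5-(2-methylpropanoyl)bicyclo[3.2.1]octane-6,8-dione | CC(C)=CC[C@@H]1C[C@]2(CC=C(C)C)C(=O)[C@@](C(=O)C(C)C)(C(=O)[C@@]2(O)C(=O)/C=C\C(C)(C)O)C1(C)C | target

Total step count: 13
Longest linear sequence: 13 steps (1 to 27)

**Steps most likely to fail**

Step 10. Two processes may go wrong. The first ring closure may show poor facial selectivity at C1, giving the epimer that cannot bridge with an equatorial C3 prenyl group. The bridging closure may also be diverted to O-acylation. The fallback sets out from 21 and returns at 22. The cascade is stopped after the first closure (LiN(SiMe3)2, THF, −78 to 0 °C, cold acidic quench), 21 is isolated and its C1 epimers are separated by chromatography. The 1,3-diketone is O-methylated with trimethylsilyldiazomethane in toluene/MeOH to the O-methyl vinylogous ester F1, which blocks the oxygen. Heating F1 in toluene at 110 °C opens the dioxinone to the acylketene, which C-acylates the enol-ether carbon C5 as in the second event of an Effenberger bicyclisation; the methyl group passes to the new diketone oxygen and gives the bicyclic methyl enol ether F2. LiCl in DMSO at 120 °C then cleaves the methyl ether to 22.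

Step 12. The strongly basic dilithio acetylide may add unselectively or cleave the polyketone by retro-Claisen fragmentation before the acyl shift. The fallback sets out from 22 and returns at 26, and reverses the polarity of both new bonds at C1′. Trione 22 is alkynylated at the central carbon of its 1,3-diketone with 1-[3-methyl-3-(triethylsilyloxy)but-1-yn-1-yl]-1,2-benziodoxol-3(1H)-one and 1,1,3,3-tetramethylguanidine in THF to give the alkynyl trione F3. Its potassium enolate (KN(SiMe3)2, THF, −78 °C) is hydroxylated with 2-(benzenesulfonyl)-3-phenyloxaziridine, and the tertiary alkoxide is warmed to rt to effect the same α-ketol contraction, giving the silyl ether F4. HF·pyridine in THF removes the triethylsilyl group to give 26.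

Step 4. Displacement at the β-branched primary triflate may be slower than decomposition of the triflate or than proton transfer and α-alkylation of the dienolate. The fallback sets out from 7 and returns at 10, and replaces the SN2 step by carbonyl addition and deoxygenation. Alcohol 7 is oxidised with Dess–Martin periodinane in CH2Cl2 to the aldehyde F5. Vinylogous aldol addition of the lithium dienolate of 8 (LiN(i-Pr)2, THF, −78 °C) gives the δ-hydroxy dioxinone F6, whose carbinol epimers are immaterial. Phenyl chlorothionoformate and pyridine convert it into the thionocarbonate F7, and Barton–McCombie reduction (Bu3SnH, AIBN, toluene, 90 °C) gives 10.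

Further compounds
F1 | step 10 | O-methyl vinylogous ester of 21 (one O-regioisomer drawn) | CC(C)=CC[C@@H]1C[C@@](CC=C(C)C)(C2=CC(=O)OC(C)(C)O2)C(OC)=C(C(=O)C(C)C)C1(C)C
F2 | step 10 | methyl enol ether of trione 22 (one O-regioisomer drawn) | CC(C)=CC[C@@H]1C[C@]2(CC=C(C)C)C(=O)[C@@](C(=O)C(C)C)(C(=O)C=C2OC)C1(C)C
F3 | step 12 | 3-[3-methyl-3-(triethylsilyloxy)but-1-yn-1-yl] derivative of 22 (drawn as the triketone) | CC(C)=CC[C@@H]1C[C@]2(CC=C(C)C)C(=O)[C@@](C(=O)C(C)C)(C(=O)C(C#CC(C)(C)O[Si](CC)(CC)CC)C2=O)C1(C)C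
F4 | step 12 | triethylsilyl ether of 26 at the side-chain tertiary hydroxyl | CC(C)=CC[C@@H]1C[C@]2(CC=C(C)C)C(=O)[C@@](C(=O)C(C)C)(C(=O)[C@@]2(O)C(=O)C#CC(C)(C)O[Si](CC)(CC)CC)C1(C)C
F5 | step 4 | (2S)-5-methyl-2-(2-methylbut-3-en-2-yl)hex-4-enal | CC(C)=CC[C@@H](C(C)(C)C=C)C=O
F6 | step 4 | 6-[(3S)-2-hydroxy-6-methyl-3-(2-methylbut-3-en-2-yl)hept-5-en-1-yl]-2,2-dimethyl-4H-1,3-dioxin-4-one (carbinol epimers) | CC(C)=CC[C@@H](C(C)(C)C=C)C(O)CC1=CC(=O)OC(C)(C)O1
F7 | step 4 | O-phenyl thionocarbonate of F6 | CC(C)=CC[C@@H](C(C)(C)C=C)C(OC(=S)Oc1ccccc1)CC1=CC(=O)OC(C)(C)O1
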